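The ratio I watched was [protic impurity] to [solid substrate]: 0.147 in Thursday's flask and 0.100 in Friday's.

| setting | Friday's | Thursday's | flask |
|---|---|---|---|
| solid substrate | 0.050 M | 0.034 M | 0.050 M |
| protic impurity | 5 mM | 5 mM | 5.00 mM |
| remark | the very flask that is asked about, followed so far | run made earlier |  |
| time |  |  | 15 d |

| run | time / d | solid substrate / % | target / % |
|---|---|---|---|
| Friday's | 0.333 | 0 | 42.5 |
| Friday's | 1.04 | 0 | 28.5 |
| Friday's | 1.67 | 1.6 | 31.2 |
| Friday's | 2.50 | 1.4 | 30.1 |
| Thursday's | 2.50 | 1.0 | 29.2 |
| Thursday's | 5.00 | 0.4 | 28.0 |
| Thursday's | 8.00 | 0 | 27.3 |
| Thursday's | 10.0 | 0.7 | 27.7 |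

(standard deviation of a reading: 1 percentage point)

1. part of the solid substrate that has turned into other species by 15 d (what has only dissolved does not count)
2. target at 15 d, in percent of the solid substrate charged
3. isomer of the product A at 15 d, in percent of the solid substrate charged
4. starting material at 15 d, in percent of the solid substrate charged

- as a solid, counted per litre of solution: solid substrate
- what was read earlier has a scatter of 1 percentage point, one standard deviation
- at the start none of the solid substrate is in solution
- what has only dissolved of solid substrate counts as not reacted
- starting material means what is dissolved; the solid is not counted in it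

Thursday's target readings lay flat from 2.50 d on, with a mean of 28.1 %. I supposed that each protic impurity took one equivalent of the charge for good, a small correction to it, and that the rest shared out in a fixed proportion. From Thursday's flask the target share, meaning target over the part of the charge that the ratio spared, came to 32.9 %. For Friday's flask at 15 d I committed to target 29.6 %; its last reading was 30.1 %. Neither isomer of the product A nor dissolved starting material had been read, so my reckoning stopped at the target.

The forecast gave target 28.5 %, isomer of the product A 68.5 %, starting material 3 % and conversion 97 %, and it read the plateau as “a first-order or equilibrium limit”.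

Friday's flask gave target 29.8 %, isomer of the product A 38.7 %, starting material 14.2 % and conversion 85.8 %. My target lay 0.20 percentage points from it.

    starting material ⇌ target (K = 2.10, k = 4.80 × 10⁻⁴ s⁻¹)
    target ⇌ isomer of the product A (K = 1.30, k = 4.00 × 10⁻⁵ s⁻¹)
    isomer of the product A ⇌ isomer of the product B (K = 0.190, k = 6.60 × 10⁻⁵ s⁻¹)
    isomer of the product B ⇌ starting material (k = 5.50 × 10⁻⁶ s⁻¹)
    solid substrate ⇌ starting material, rate k5*(cs5 - [starting material]) while solid is left; crystals form when [starting material] > cs5 (solubility = 20.0 mM, k = 3.80 × 10⁻⁴ s⁻¹)
    starting material + protic impurity → quenched substrate (k = 0.00210 L mol⁻¹ s⁻¹)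

In Friday's flask quenched substrate stood at 10.0 % of the charge at 15.0 d, which matched the ratio. Protic impurity, the limiting reagent of the quenching step, stood at 0 % of its charge in that flask. The neighbouring flask changed one setting: [protic impurity] was 0.020 M, or 0.400 equiv. The same target share gave 19.7 % target there. That flask ended with quenched substrate 40.0 % and target 19.8 %.

The earlier runs and the new flask are simulated for substances that don't exist; noise was put on by code.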